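**Plan**

1. Lactone numbering: O1, C2(=O), C3, C4, C5; C7' is the benzylic carbon of the catechol arm. The target is the trans (3R,4R) lactone, with the 3,4-dimethoxybenzyl group on C3 and the 3,4-dihydroxybenzyl group on C4.
2. Enabling feature: C5 is an unsubstituted O–CH2 on C4, and C4–H becomes enolisable once C7' is held as an aryl ketone. C5 can therefore come from CH2=O, and C4 can equilibrate trans to C3.
3. Retrosynthesis: C7' is raised to a ketone and the catechol is benzylated; C4–C5 and O1–C2 are cut to give formaldehyde and an (R)-2-benzyl-3-aroylpropanoic acid; then C7'–aryl (acyl–aryl coupling) and C3–C4 (auxiliary enolate alkylation) are cut.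
4. Forward: the chain is built by auxiliary loading, alkylation (C3–C4), Negishi acylation (C7'–aryl) and auxiliary removal. The lactone, the only ring formed, closes in step 7. Hydrogenolysis then turns C7'=O into CH2 and frees the catechol.
5. Stereochemistry: C3 comes from the (S)-4-benzyloxazolidinone-directed alkylation; C4 is relayed from C3 by acid-mediated equilibration through the ketone enol.

Key step: step 7

**Route**

Step 1
Reactants: 1 3-(3,4-dimethoxyphenyl)propanoic acid; 2 (S)-4-benzyloxazolidin-2-one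
Product: 4 (S)-4-benzyl-3-[3-(3,4-dimethoxyphenyl)propanoyl]oxazolidin-2-one, via mixed pivalic anhydride 3 (not isolated)
Conditions: PivCl, Et3N, THF, −20 °C; then LiCl, 2, −20 °C to rt
Reagents that add atoms: none
Why: N-acylation of the oxazolidinone through a mixed anhydride (LiCl/Et3N activation) is the standard way to load an Evans auxiliary, the hindered pivaloyl carbonyl directing the nitrogen to the arylpropanoyl carbonyl.

Step 2
Reactants: 4 (S)-4-benzyl-3-[3-(3,4-dimethoxyphenyl)propanoyl]oxazolidin-2-one; 5 tert-butyl bromoacetate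
Product: 7 tert-butyl (R)-4-[(S)-4-benzyl-2-oxooxazolidin-3-yl]-3-(3,4-dimethoxybenzyl)-4-oxobutanoate, via sodium Z-enolate 6 (not isolated)
Conditions: NaHMDS (1.1 equiv), THF, −78 °C; then 5, −78 to −40 °C
Reagents that add atoms: none
Why: Evans asymmetric alkylation: the chelated Z-enolate is shielded on one face by the benzyl group of the auxiliary, so the SN2 attack on the bromoacetate occurs on the opposite face and should set the future C3 as (R) while forming C3–C4.

Step 3
Reactants: 7 tert-butyl (R)-4-[(S)-4-benzyl-2-oxooxazolidin-3-yl]-3-(3,4-dimethoxybenzyl)-4-oxobutanoate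
Product: 8 (R)-4-[(S)-4-benzyl-2-oxooxazolidin-3-yl]-3-(3,4-dimethoxybenzyl)-4-oxobutanoic acid
Conditions: TFA, CH2Cl2, 0 °C to rt
Reagents that add atoms: none
Why: Acidolysis of a tert-butyl ester (E1 loss of isobutene) should free the acid without touching the imide, the aryl methyl ethers or the stereocentre.

Step 4
Reactants: 9 4-bromocatechol
Product: 10 1,2-bis(benzyloxy)-4-bromobenzene
Conditions: BnBr (2.2 equiv), K2CO3, DMF, 60 °C, N2
Reagents that add atoms: benzyl bromide, BrCc1ccccc1
Why: Williamson ether synthesis masks both phenols as benzyl ethers, which tolerate the organometallic, peroxide, hydroxide and acid steps and leave in the final hydrogenation.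

Step 5
Reactants: 8 (R)-4-[(S)-4-benzyl-2-oxooxazolidin-3-yl]-3-(3,4-dimethoxybenzyl)-4-oxobutanoic acid; 10 1,2-bis(benzyloxy)-4-bromobenzene
Product: 14 (S)-4-benzyl-3-[(R)-4-[3,4-bis(benzyloxy)phenyl]-2-(3,4-dimethoxybenzyl)-4-oxobutanoyl]oxazolidin-2-one, via acyl chloride 11 (not isolated), via aryllithium 12 (not isolated), via arylzinc chloride 13 (not isolated)
Conditions: 8, (COCl)2, cat. DMF, CH2Cl2, 0 °C to rt, evaporate; 10, n-BuLi, THF, −78 °C, then ZnCl2, −78 to 0 °C; combine, Pd(PPh3)4 (5 mol %), THF, 0 °C to rt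
Reagents that add atoms: none
Why: Negishi acylation: zerovalent palladium inserts into the acyl C–Cl bond, and transmetallation from the arylzinc followed by reductive elimination forms the C7'–aryl ketone bond; the arylzinc is too mild to attack the imide or to deprotonate next to the stereocentre.

Step 6
Reactants: 14 (S)-4-benzyl-3-[(R)-4-[3,4-bis(benzyloxy)phenyl]-2-(3,4-dimethoxybenzyl)-4-oxobutanoyl]oxazolidin-2-one
Product: 16 (R)-4-[3,4-bis(benzyloxy)phenyl]-2-(3,4-dimethoxybenzyl)-4-oxobutanoic acid, via peroxy acid 15 (not isolated)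
Conditions: LiOH, 30% aq H2O2, THF/H2O, 0 °C; aq Na2SO3; 1 M HCl to pH 2
Reagents that add atoms: hydrogen peroxide, OO
Why: Evans hydroperoxide cleavage: HOO− attacks the exocyclic imide carbonyl selectively at 0 °C and sulfite reduces the resulting peroxy acid, so the auxiliary is released without enolising the alpha-stereocentre, and the electron-rich aryl ketone should be inert to hydroperoxide at this temperature.

Step 7
Reactants: 16 (R)-4-[3,4-bis(benzyloxy)phenyl]-2-(3,4-dimethoxybenzyl)-4-oxobutanoic acid; 17 formaldehyde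
Product: 20 (3R,4R)-4-[3,4-bis(benzyloxy)benzoyl]-3-(3,4-dimethoxybenzyl)dihydrofuran-2(3H)-one, via hydroxymethyl keto acid 18 (not isolated), via epimeric lactone mixture 19 (not isolated)
Conditions: 17 (37% aq, 1.2 equiv), NaOH (2.1 equiv), THF/H2O, 0 °C to rt; 2 M HCl to pH 1, EtOAc extraction; then TsOH·H2O (0.2 equiv), toluene, 60 °C
Reagents that add atoms: none
Why: In aqueous NaOH the acid is a carboxylate, so C3–H is not removed and only the aryl ketone enolises, at C4; this enolate adds to formaldehyde in a crossed (Tollens-type) aldol, forming C4–C5 and giving 18. The closest known reaction type is the base-mediated hydroxymethylation–lactonisation of 3-aroylpropanoic acids to 4-aroylbutyrolactones, applied here to a 2-benzyl member of that class. On acidification the gamma-hydroxy acid closes O1–C2 by a 5-exo-trig acyl substitution (acid-catalysed lactonisation), giving 19 as a mixture at C4. C4, the one new stereocentre, is set under thermodynamic control: TsOH equilibrates it through the ketone enol until the aroyl group sits trans to the (R)-C3 benzyl group, i.e. (3R,4R), so the facial selectivity of the aldol itself does not matter. The step needs mono-addition, no dehydration and an intact C3: the near-stoichiometric formaldehyde charge and the tertiary C4–H left after one addition limit over-reaction; low temperature and prompt acidification limit E1cB loss of water, and once the lactone is closed, opening by elimination would be the reverse of a disfavoured 5-endo-trig closure; C3–H is flanked only by a carboxylate in base and a lactone carbonyl in acid, neither of which enolises under these conditions.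

Step 8
Reactants: 20 (3R,4R)-4-[3,4-bis(benzyloxy)benzoyl]-3-(3,4-dimethoxybenzyl)dihydrofuran-2(3H)-one
Product: 23 (3R,4R)-4-(3,4-dihydroxybenzyl)-3-(3,4-dimethoxybenzyl)dihydrofuran-2(3H)-one, via catechol ketone 21 (not isolated), via benzylic alcohol 22 (not isolated)
Conditions: H2 (4 atm), 10% Pd/C, EtOH/AcOH, 50 °C
Reagents that add atoms: none
Why: Catalytic hydrogenolysis over Pd/C cleaves both O-benzyl ethers and reduces the electron-rich aryl ketone through the benzylic alcohol to CH2 (benzylic C–O hydrogenolysis assisted by the para-hydroxyl group, as in the conversion of 7-oxo and 7-hydroxy lignan lactones into their deoxy forms) without touching C3 or C4; acetic acid is the only acid present so that benzylic-cation cyclisation onto the dimethoxyphenyl ring is not invited.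

**Compound list**

1 | 3-(3,4-dimethoxyphenyl)propanoic acid | COc1ccc(CCC(=O)O)cc1OC | starting material
2 | (S)-4-benzyloxazolidin-2-one | O=C1N[C@@H](Cc2ccccc2)CO1 | starting material
3 | 3-(3,4-dimethoxyphenyl)propanoic pivalic anhydride | COc1ccc(CCC(=O)OC(=O)C(C)(C)C)cc1OC | intermediate
4 | (S)-4-benzyl-3-[3-(3,4-dimethoxyphenyl)propanoyl]oxazolidin-2-one | COc1ccc(CCC(=O)N2[C@@H](Cc3ccccc3)COC2=O)cc1OC | intermediate
5 | tert-butyl bromoacetate | CC(C)(C)OC(=O)CBr | starting material
6 | sodium (Z)-enolate of 4 | COc1ccc(C/C=C(\[O-])N2[C@@H](Cc3ccccc3)COC2=O)cc1OC.[Na+] | intermediate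
7 | tert-butyl (R)-4-[(S)-4-benzyl-2-oxooxazolidin-3-yl]-3-(3,4-dimethoxybenzyl)-4-oxobutanoate | COc1ccc(C[C@H](CC(=O)OC(C)(C)C)C(=O)N2[C@@H](Cc3ccccc3)COC2=O)cc1OC | intermediate
8 | (R)-4-[(S)-4-benzyl-2-oxooxazolidin-3-yl]-3-(3,4-dimethoxybenzyl)-4-oxobutanoic acid | COc1ccc(C[C@H](CC(=O)O)C(=O)N2[C@@H](Cc3ccccc3)COC2=O)cc1OC | intermediate
9 | 4-bromocatechol (4-bromobenzene-1,2-diol) | Oc1ccc(Br)cc1O | starting material
10 | 1,2-bis(benzyloxy)-4-bromobenzene | Brc1ccc(OCc2ccccc2)c(OCc2ccccc2)c1 | intermediate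
11 | (R)-4-[(S)-4-benzyl-2-oxooxazolidin-3-yl]-3-(3,4-dimethoxybenzyl)-4-oxobutanoyl chloride | COc1ccc(C[C@H](CC(=O)Cl)C(=O)N2[C@@H](Cc3ccccc3)COC2=O)cc1OC | intermediate
12 | [3,4-bis(benzyloxy)phenyl]lithium | [Li]c1ccc(OCc2ccccc2)c(OCc2ccccc2)c1 | intermediate
13 | [3,4-bis(benzyloxy)phenyl]zinc chloride | Cl[Zn]c1ccc(OCc2ccccc2)c(OCc2ccccc2)c1 | intermediate
14 | (S)-4-benzyl-3-[(R)-4-[3,4-bis(benzyloxy)phenyl]-2-(3,4-dimethoxybenzyl)-4-oxobutanoyl]oxazolidin-2-one | COc1ccc(C[C@H](CC(=O)c2ccc(OCc3ccccc3)c(OCc3ccccc3)c2)C(=O)N2[C@@H](Cc3ccccc3)COC2=O)cc1OC | intermediate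
15 | (R)-4-[3,4-bis(benzyloxy)phenyl]-2-(3,4-dimethoxybenzyl)-4-oxobutaneperoxoic acid | COc1ccc(C[C@H](CC(=O)c2ccc(OCc3ccccc3)c(OCc3ccccc3)c2)C(=O)OO)cc1OC | intermediate
16 | (R)-4-[3,4-bis(benzyloxy)phenyl]-2-(3,4-dimethoxybenzyl)-4-oxobutanoic acid | COc1ccc(C[C@H](CC(=O)c2ccc(OCc3ccccc3)c(OCc3ccccc3)c2)C(=O)O)cc1OC | intermediate
17 | formaldehyde | C=O | starting material
18 | (2R)-4-[3,4-bis(benzyloxy)phenyl]-2-(3,4-dimethoxybenzyl)-3-(hydroxymethyl)-4-oxobutanoic acid (C3 epimers) | COc1ccc(C[C@H](C(CO)C(=O)c2ccc(OCc3ccccc3)c(OCc3ccccc3)c2)C(=O)O)cc1OC | intermediate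
19 | (3R)-4-[3,4-bis(benzyloxy)benzoyl]-3-(3,4-dimethoxybenzyl)dihydrofuran-2(3H)-one (C4 epimers) | COc1ccc(C[C@H]2C(=O)OCC2C(=O)c2ccc(OCc3ccccc3)c(OCc3ccccc3)c2)cc1OC | intermediate
20 | (3R,4R)-4-[3,4-bis(benzyloxy)benzoyl]-3-(3,4-dimethoxybenzyl)dihydrofuran-2(3H)-one | COc1ccc(C[C@H]2C(=O)OC[C@@H]2C(=O)c2ccc(OCc3ccccc3)c(OCc3ccccc3)c2)cc1OC | intermediate
21 | (3R,4R)-4-(3,4-dihydroxybenzoyl)-3-(3,4-dimethoxybenzyl)dihydrofuran-2(3H)-one | COc1ccc(C[C@H]2C(=O)OC[C@@H]2C(=O)c2ccc(O)c(O)c2)cc1OC | intermediate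
22 | (3R,4R)-4-[(3,4-dihydroxyphenyl)(hydroxy)methyl]-3-(3,4-dimethoxybenzyl)dihydrofuran-2(3H)-one (carbinol epimers) | COc1ccc(C[C@H]2C(=O)OC[C@@H]2C(O)c2ccc(O)c(O)c2)cc1OC | intermediate
23 | (3R,4R)-4-(3,4-dihydroxybenzyl)-3-(3,4-dimethoxybenzyl)dihydrofuran-2(3H)-one | COc1ccc(C[C@H]2C(=O)OC[C@@H]2Cc2ccc(O)c(O)c2)cc1OC | target

**Step count**

Total: 8 steps. Longest linear sequence: 7 steps (steps 1, 2, 3, 5, 6, 7, 8 from acid 1); step 4 is a one-step side branch.

**Steps most likely to fail**

Step 7. Under aqueous hydroxide the aldol adduct may lose water to an alpha-methylene ketone, after which C3–H becomes vinylogously acidic and the C3 configuration erodes. A second formaldehyde may also add at C4, or retro-aldol may hold conversion low. The fallback forms the same two bonds by a Mukaiyama hydroxymethylation under Lewis-acid conditions, with no Brønsted base. It sets out from 16, which is esterified (MeI, KHCO3, DMF) to methyl (R)-4-[3,4-bis(benzyloxy)phenyl]-2-(3,4-dimethoxybenzyl)-4-oxobutanoate F1. Soft enolisation of the ketone only (TMSOTf 1.1 equiv, Et3N, CH2Cl2, 0 °C) should give methyl (R,Z)-4-[3,4-bis(benzyloxy)phenyl]-2-(3,4-dimethoxybenzyl)-4-(trimethylsilyloxy)but-3-enoate F2. Aqueous formaldehyde with Yb(OTf)3 in THF/H2O at rt should then give methyl (2R)-4-[3,4-bis(benzyloxy)phenyl]-2-(3,4-dimethoxybenzyl)-3-(hydroxymethyl)-4-oxobutanoate F3 as C3 epimers. TsOH in toluene at 60 °C lactonises F3 with loss of methanol and equilibrates C4, so the fallback comes back to the route at 20.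

Step 5. The acyl chloride may be consumed before coupling, by intramolecular Friedel–Crafts attack of the dimethoxyphenyl ring under zinc halide Lewis acidity or by participation of the imide carbonyl, and the arylzinc may homocouple. The fallback replaces the acyl chloride by an isolable thioester and uses a Fukuyama coupling. It sets out from 8, which with EtSH, EDC·HCl and DMAP in CH2Cl2 should give S-ethyl (R)-4-[(S)-4-benzyl-2-oxooxazolidin-3-yl]-3-(3,4-dimethoxybenzyl)-4-oxobutanethioate F4. Coupling of F4 with arylzinc chloride 13 (made from 10 as in step 5) under PdCl2(PPh3)2 in THF/toluene at rt comes back to the route at 14.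

Step 8. O-Debenzylation may outrun carbonyl reduction and leave a para-hydroxyaryl ketone that resists hydrogenation, so the reduction stalls. Forcing it with stronger acid would invite Friedel–Crafts cyclisation of the benzylic cation onto the dimethoxyphenyl ring. The fallback reduces the carbonyl with hydride before any hydrogenolysis. It sets out from 20, which with NaBH4 and CeCl3·7H2O in MeOH/THF at −40 °C (Luche conditions, lactone untouched) should give (3R,4R)-4-{[3,4-bis(benzyloxy)phenyl](hydroxy)methyl}-3-(3,4-dimethoxybenzyl)dihydrofuran-2(3H)-one F5 as carbinol epimers. H2 over 10% Pd/C in EtOH at rt then removes both benzyl ethers and hydrogenolyses the para-hydroxybenzylic C–O bond under neutral conditions, coming back to the route at 23.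

**Further compounds**

F1 | step 7 | methyl (R)-4-[3,4-bis(benzyloxy)phenyl]-2-(3,4-dimethoxybenzyl)-4-oxobutanoate | COc1ccc(C[C@H](CC(=O)c2ccc(OCc3ccccc3)c(OCc3ccccc3)c2)C(=O)OC)cc1OC
F2 | step 7 | methyl (R,Z)-4-[3,4-bis(benzyloxy)phenyl]-2-(3,4-dimethoxybenzyl)-4-(trimethylsilyloxy)but-3-enoate | COc1ccc(C[C@H](/C=C(\O[Si](C)(C)C)c2ccc(OCc3ccccc3)c(OCc3ccccc3)c2)C(=O)OC)cc1OC
F3 | step 7 | methyl (2R)-4-[3,4-bis(benzyloxy)phenyl]-2-(3,4-dimethoxybenzyl)-3-(hydroxymethyl)-4-oxobutanoate (C3 epimers) | COc1ccc(C[C@H](C(CO)C(=O)c2ccc(OCc3ccccc3)c(OCc3ccccc3)c2)C(=O)OC)cc1OC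
F4 | step 5 | S-ethyl (R)-4-[(S)-4-benzyl-2-oxooxazolidin-3-yl]-3-(3,4-dimethoxybenzyl)-4-oxobutanethioate | COc1ccc(C[C@H](CC(=O)SCC)C(=O)N2[C@@H](Cc3ccccc3)COC2=O)cc1OC
F5 | step 8 | (3R,4R)-4-{[3,4-bis(benzyloxy)phenyl](hydroxy)methyl}-3-(3,4-dimethoxybenzyl)dihydrofuran-2(3H)-one (carbinol epimers) | COc1ccc(C[C@H]2C(=O)OC[C@@H]2C(O)c2ccc(OCc3ccccc3)c(OCc3ccccc3)c2)cc1OC
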